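**Retrosynthetic overview** (C7 = carbinol carbon, C8 = ether-bearing carbon)
- Last cut: the aryl–alkenyl bond (Suzuki–Miyaura). An aryl bromide stands in for the cinnamyl alcohol arm, so the radical-sensitive styrenyl alkene is absent from the key step.
- Key cut: C7–C8. C7 is the carbonyl carbon of 3,4,5-trimethoxybenzaldehyde. C8 bears oxygen and is by nature an oxocarbenium-type electrophile; here it is used with inverted polarity as a 1-aryloxyethylchromium nucleophile.
- That nucleophile is released from a racemic 2-aryloxypropanoic acid by photoredox loss of CO2. A chiral chromium catalyst sets 7R and 8R (threo) in the same bond-forming event, already at the final oxidation level.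
- The acid comes from 4-bromo-2,6-dimethoxyphenol and 2-bromopropanoic acid by ether synthesis.
- No ring is formed at any stage: both benzene rings are bought intact.

Assumption: the (3aS,8aR) hand of the indanyl bis(oxazoline) ligand L* is taken to leave the Si face of the bound aldehyde open (7R); if a first analytical run shows the opposite sense, the equally available (3aR,8aS) hand is used and nothing else changes; the bromophenol and the hydroxypropenyl pinacol boronate are taken as catalogue items.

**Step 1**
Reactants: 1 4-bromo-2,6-dimethoxyphenol; 2 rac-2-bromopropanoic acid (1.5 equiv)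
Product: 4 rac-2-(4-bromo-2,6-dimethoxyphenoxy)propanoic acid, via sodium carboxylate 3 (not isolated)
Conditions: NaOH (3.5 equiv), H2O, N2, reflux, 6 h; then aq HCl, pH 2, 0 °C
Reagents that add atoms: none
Why: Williamson ether synthesis (SN2 of the phenoxide on the α-bromocarboxylate), the reaction run on scale for aryloxypropionic acids; the new stereocentre is deliberately left racemic because step 2 erases it.

**Step 2 (key step)**
Reactants: 4 rac-2-(4-bromo-2,6-dimethoxyphenoxy)propanoic acid (1.5 equiv); 5 3,4,5-trimethoxybenzaldehyde
Product: 9 (1R,2R)-2-(4-bromo-2,6-dimethoxyphenoxy)-1-(3,4,5-trimethoxyphenyl)propan-1-ol, via aryloxyethyl radical 6 (not isolated), via aryloxyethylchromium dichloride 7 (not isolated), via chromium alkoxide 8 (not isolated)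
Conditions: CrCl2 (10 mol %), L* = (3aS,3a'S,8aR,8a'R)-2,2'-(propane-2,2-diyl)bis(3a,8a-dihydro-8H-indeno[1,2-d]oxazole) (12 mol %), 4CzIPN (2 mol %), 2,4,6-collidine (30 mol %), THF–MeCN 1:1, 450 nm LEDs, 10 °C, 24 h
Reagents that add atoms: none
Why: Proposed new method: a photoredox/chromium radical–polar crossover carbonyl addition of Nozaki–Hiyama–Kishi type, in which excited 4CzIPN effects oxidative decarboxylation of 4 to the planar, stereochemically blank radical 6, divalent chromium (regenerated from trivalent chromium by the reduced dye) traps 6 to give alkylchromium 7, a carbanion equivalent at an O-bearing carbon that normally reacts as an electrophile, and 7 adds to the carbonyl carbon of 5 to give alkoxide 8, which the collidine proton shuttle protonates to release 9; the Cr–C bond of 7 homolyses reversibly, so its two C8 epimers interconvert and the racemic acid is funnelled (Curtin–Hammett) through the lowest closed four-centre transition state, where L* leaves the Si face of the bound aldehyde open (7R) and the bulky aryloxy group lies in the Cr–C–C–O plane pointing away from the aldehyde while C8–H faces the trimethoxyphenyl ring and CH3 faces the formyl H (8R, threo); the closest known reaction types are the photoredox/chromium addition of α-amino carbanion equivalents to aldehydes, the chromium-mediated decarboxylative alkylation of aldehydes with redox-active esters, the enantioselective photoredox/chromium–bis(oxazoline) allylation of aldehydes and the chromium-catalysed asymmetric cross aza-pinacol coupling, which sets two vicinal stereocentres from an α-heteroatom radical.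

**Step 3**
Reactants: 9 (1R,2R)-2-(4-bromo-2,6-dimethoxyphenoxy)-1-(3,4,5-trimethoxyphenyl)propan-1-ol; 10 (E)-3-(4,4,5,5-tetramethyl-1,3,2-dioxaborolan-2-yl)prop-2-en-1-ol (1.3 equiv)
Product: 11 (1R,2R)-2-{4-[(1E)-3-hydroxyprop-1-en-1-yl]-2,6-dimethoxyphenoxy}-1-(3,4,5-trimethoxyphenyl)propan-1-ol
Conditions: Pd(OAc)2 (3 mol %), SPhos (6 mol %), K2CO3 (2 equiv), 1,4-dioxane–H2O 5:1, 80 °C, 4 h
Reagents that add atoms: none
Why: Suzuki–Miyaura coupling keeps the E geometry of the alkenylboronate, tolerates both free hydroxyl groups, and its mild carbonate base cannot touch C7 or C8, which carry neither an acidic hydrogen nor a leaving group.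

**Compound list**
1 | 4-bromo-2,6-dimethoxyphenol | COc1cc(Br)cc(OC)c1O | starting material
2 | rac-2-bromopropanoic acid | CC(Br)C(=O)O | starting material
3 | sodium rac-2-(4-bromo-2,6-dimethoxyphenoxy)propanoate | CC(Oc1c(OC)cc(Br)cc1OC)C(=O)[O-].[Na+] | intermediate
4 | rac-2-(4-bromo-2,6-dimethoxyphenoxy)propanoic acid | CC(Oc1c(OC)cc(Br)cc1OC)C(=O)O | intermediate
5 | 3,4,5-trimethoxybenzaldehyde | COc1cc(C=O)cc(OC)c1OC | starting material
6 | 1-(4-bromo-2,6-dimethoxyphenoxy)ethyl radical (planar, no stereochemistry) | C[CH]Oc1c(OC)cc(Br)cc1OC | intermediate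
7 | [1-(4-bromo-2,6-dimethoxyphenoxy)ethyl]chromium dichloride (trivalent chromium; ligand L* omitted; C8 configurationally labile) | CC([Cr](Cl)Cl)Oc1c(OC)cc(Br)cc1OC | intermediate
8 | dichlorochromium alkoxide of 9 (trivalent chromium; ligand L* omitted; 7R,8R) | COc1cc([C@@H](O[Cr](Cl)Cl)[C@@H](C)Oc2c(OC)cc(Br)cc2OC)cc(OC)c1OC | intermediate
9 | (1R,2R)-2-(4-bromo-2,6-dimethoxyphenoxy)-1-(3,4,5-trimethoxyphenyl)propan-1-ol (threo) | COc1cc([C@@H](O)[C@@H](C)Oc2c(OC)cc(Br)cc2OC)cc(OC)c1OC | intermediate
10 | (E)-3-(4,4,5,5-tetramethyl-1,3,2-dioxaborolan-2-yl)prop-2-en-1-ol | OC/C=C/B1OC(C)(C)C(C)(C)O1 | starting material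
11 | (1R,2R)-2-{4-[(1E)-3-hydroxyprop-1-en-1-yl]-2,6-dimethoxyphenoxy}-1-(3,4,5-trimethoxyphenyl)propan-1-ol | COc1cc([C@@H](O)[C@@H](C)Oc2c(OC)cc(/C=C/CO)cc2OC)cc(OC)c1OC | target

**Total step count:** 3. **Longest linear sequence:** 3 steps (1 → 4 → 9 → 11).

**Steps most likely to fail**

Step 2 (highest risk).
- Acid may protonate 7 to the ethyl aryl ether faster than 7 adds to the electron-rich aldehyde.
- 5 may dimerise by pinacol coupling.
- The dr and ee of an untested substrate/ligand pair may be modest. The aryl bromide itself is inert to divalent chromium when no nickel is present.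

The fallback sets out from 4 and 5 and comes back to the route at 9. Acid 4 is condensed with N-hydroxyphthalimide (N,N'-diisopropylcarbodiimide, DMAP, CH2Cl2) to the redox-active N-hydroxyphthalimide ester F1. A carbene from an N-aryl thiazolium salt (10 mol %, Cs2CO3, DMSO, 60 °C) turns 5 into an acyl anion equivalent that reduces F1 by one electron. The resulting radical pair collapses to the racemic α-aryloxy ketone F2, so the C7–C8 bond is still made with inverted polarity, now at C7. Asymmetric transfer hydrogenation under dynamic kinetic resolution (RuCl[(S,S)-TsDPEN](p-cymene), HCO2H–Et3N 5:2, 40 °C) then reduces the readily racemising F2 to 9. The 7R sense and the threo relation follow the benzoin to (R,R)-hydrobenzoin behaviour of this catalyst hand.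

Step 3. Oxidative addition to the electron-rich bromide may be slow enough for 10 to protodeboronate or oligomerise. The fallback sets out from 9 and comes back at 11. A Heck reaction with methyl acrylate (Pd(OAc)2, P(o-tol)3, Et3N, DMF, 100 °C) gives the methyl cinnamate F3. i-Bu2AlH (4 equiv, CH2Cl2, −78 °C) then reduces F3 to the allylic alcohol 11 without touching C7 or C8.

Step 1. Hydrolysis of 2 to lactic acid may outrun O-alkylation of the doubly ortho-substituted phenoxide. The fallback sets out from 1 and comes back at 3. Mitsunobu etherification of 1 with racemic methyl lactate (PPh3, diisopropyl azodicarboxylate, THF, 0 °C to rt) gives the methyl ester F4. NaOH in THF–H2O saponifies F4 to sodium carboxylate 3, which is acidified as in step 1.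

**Further compounds**
F1 | step 2 | 1,3-dioxoisoindolin-2-yl rac-2-(4-bromo-2,6-dimethoxyphenoxy)propanoate | CC(Oc1c(OC)cc(Br)cc1OC)C(=O)ON1C(=O)c2ccccc2C1=O
F2 | step 2 | rac-2-(4-bromo-2,6-dimethoxyphenoxy)-1-(3,4,5-trimethoxyphenyl)propan-1-one | COc1cc(C(=O)C(C)Oc2c(OC)cc(Br)cc2OC)cc(OC)c1OC
F3 | step 3 | methyl (E)-3-(4-{[(1R,2R)-1-hydroxy-1-(3,4,5-trimethoxyphenyl)propan-2-yl]oxy}-3,5-dimethoxyphenyl)prop-2-enoate | COc1cc([C@@H](O)[C@@H](C)Oc2c(OC)cc(/C=C/C(=O)OC)cc2OC)cc(OC)c1OC
F4 | step 1 | methyl rac-2-(4-bromo-2,6-dimethoxyphenoxy)propanoate | COC(=O)C(C)Oc1c(OC)cc(Br)cc1OC
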